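**Retrosynthetic overview**
1. Target 26 ⇒ silyl ether 25 ⇒ diol 24 by C–O disconnection (SN1 cycloetherification); this is the only permanent ring and it is closed in the second-to-last step.
2. Diol 24 ⇒ syringyl-lithium 22 + lactol 19 (a temporary ring that masks a γ-hydroxy aldehyde) ⇒ alkene cleavage of 16.
3. Alcohol 16 ⇒ Felkin reduction of aryl ketone 15 ⇒ veratryl-lithium 13 + Weinreb amide 11 of acid 8.
4. erythro-2,3-Dimethyl acid 8 ⇒ Ireland–Claisen rearrangement of ester 4, where 1,3-chirality transfer sets both methyl-bearing centres.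
5. Ester 4 ⇒ (R)-allylic alcohol 2 ⇒ ketoreductase reduction of achiral enone 1, the sole source of absolute configuration.

Assumption: a commercial ketoreductase screening panel supplies an (R)-selective (anti-Prelog) enzyme for enone 1, and LDA, n-BuLi and L-Selectride are bought as solutions.

**Route**

Step 1
Reactants: 1 (3E)-pent-3-en-2-one
Product: 2 (2R,3E)-pent-3-en-2-ol
Conditions: (R)-selective ketoreductase (NADPH-dependent alcohol dehydrogenase, Lactobacillus type), NADP+ (cat.), i-PrOH, phosphate buffer pH 7, 30 °C; MTBE extraction, distillation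
Reagents that add atoms: none
Why: Biocatalytic asymmetric ketone reduction with isopropanol-coupled cofactor recycling delivers hydride to one carbonyl face only (anti-Prelog), setting the (R) carbinol in high ee and leaving the conjugated alkene untouched.

Step 2
Reactants: 2 (2R,3E)-pent-3-en-2-ol; 3 propanoyl chloride
Product: 4 (2R,3E)-pent-3-en-2-yl propanoate
Conditions: Et3N, DMAP (cat.), CH2Cl2, 0 °C → rt
Reagents that add atoms: none
Why: DMAP-catalysed O-acylation under basic conditions cannot ionise or transpose the allylic stereocentre.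

Step 3
Reactants: 4 (2R,3E)-pent-3-en-2-yl propanoate
Product: 8 (2S,3S,4E)-2,3-dimethylhex-4-enoic acid, via lithium enolate 5 (not isolated), via silyl ketene acetal 6 (not isolated), via trimethylsilyl ester 7 (not isolated)
Conditions: LDA, THF, −78 °C; TMSCl/Et3N, −78 °C → rt, then 50 °C; 1 M HCl
Reagents that add atoms: none
Why: Ireland–Claisen rearrangement: kinetic deprotonation in THF gives the enolate with methyl cis to the allyloxy oxygen, and the chair [3,3] shift with the carbinol methyl equatorial transfers the (R) centre suprafacially to the new erythro C2 (S)/C3 (S) pair and an E alkene (dr about 9:1 expected).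

Step 4
Reactants: 8 (2S,3S,4E)-2,3-dimethylhex-4-enoic acid; 9 N,O-dimethylhydroxylamine hydrochloride
Product: 11 (2S,3S,4E)-N-methoxy-N,2,3-trimethylhex-4-enamide, via acyl imidazole 10 (not isolated)
Conditions: CDI, CH2Cl2, rt; then 9, rt
Reagents that add atoms: none
Why: Carbonyldiimidazole activation followed by aminolysis (Weinreb amide synthesis) runs near neutrality and does not epimerise the α-methyl centre.

Step 5
Reactants: 11 (2S,3S,4E)-N-methoxy-N,2,3-trimethylhex-4-enamide; 12 4-bromo-1,2-dimethoxybenzene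
Product: 15 (2S,3S,4E)-1-(3,4-dimethoxyphenyl)-2,3-dimethylhex-4-en-1-one, via aryllithium 13 (not isolated), via tetrahedral adduct 14 (not isolated)
Conditions: 12 (1.3 equiv), n-BuLi, THF, −78 °C; add 11, −78 → 0 °C; 1 M HCl quench
Reagents that add atoms: none
Why: Bromine–lithium exchange then Weinreb ketone synthesis: the chelated tetrahedral adduct survives until the acidic quench, so there is no over-addition and the α-centre is never exposed as a free ketone to base.

Step 6
Reactants: 15 (2S,3S,4E)-1-(3,4-dimethoxyphenyl)-2,3-dimethylhex-4-en-1-one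
Product: 16 (1S,2S,3S,4E)-1-(3,4-dimethoxyphenyl)-2,3-dimethylhex-4-en-1-ol
Conditions: L-Selectride, THF, −78 °C; H2O quench
Reagents that add atoms: none
Why: Felkin–Anh reduction with a bulky hydride attacks anti to the large sec-alkyl group and gives the 1,2-anti alcohol, C1 (S), which is the configuration that places the aryl trans to its neighbouring methyl in the ring.

Step 7
Reactants: 16 (1S,2S,3S,4E)-1-(3,4-dimethoxyphenyl)-2,3-dimethylhex-4-en-1-ol
Product: 19 (3R,4S,5S)-5-(3,4-dimethoxyphenyl)-3,4-dimethyloxolan-2-ol (anomer mixture), via triol 17 (not isolated), via hydroxy aldehyde 18 (not isolated)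
Conditions: OsO4 (2 mol %), NaIO4, 2,6-lutidine, dioxane/H2O 3:1, rt
Reagents that add atoms: osmium tetroxide O=[Os](=O)(=O)=O; sodium periodate [Na+].[O-]I(=O)(=O)=O
Why: Lemieux–Johnson oxidation (catalytic dihydroxylation then periodate glycol cleavage) removes the propenyl terminus as acetaldehyde, and the γ-hydroxy aldehyde closes to the lactol; the buffered medium spares the α-methyl centre and the dimethoxyarene.

Step 8
Reactants: 20 4-bromo-2,6-dimethoxyphenol
Product: 21 (4-bromo-2,6-dimethoxyphenoxy)(tert-butyl)dimethylsilane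
Conditions: TBSCl, imidazole, DMF, rt
Reagents that add atoms: tert-butyldimethylsilyl chloride CC(C)(C)[Si](C)(C)Cl
Why: Imidazole-assisted silylation of the phenol gives an ether that tolerates BuLi and is removed by fluoride.

Step 9
Reactants: 19 (3R,4S,5S)-5-(3,4-dimethoxyphenyl)-3,4-dimethyloxolan-2-ol (anomer mixture); 21 (4-bromo-2,6-dimethoxyphenoxy)(tert-butyl)dimethylsilane
Product: 24 (1S,2S,3R)-4-{4-[tert-butyl(dimethyl)silyl]oxy-3,5-dimethoxyphenyl}-1-(3,4-dimethoxyphenyl)-2,3-dimethylbutane-1,4-diol (C4 epimer mixture), via aryllithium 22 (not isolated), via aldehyde alkoxide 23 (not isolated)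
Conditions: 21 (3 equiv), n-BuLi (2.9 equiv), THF, −78 °C; add 19, −78 → 0 °C; H2O quench
Reagents that add atoms: none
Why: Bromine–lithium exchange then 1,2-addition: one equivalent deprotonates the lactol, whose ring-opened aldehyde is captured by the next; the new carbinol forms as an epimer mixture, which does not matter because that centre is ionised in step 10.

Step 10
Reactants: 24 (1S,2S,3R)-4-{4-[tert-butyl(dimethyl)silyl]oxy-3,5-dimethoxyphenyl}-1-(3,4-dimethoxyphenyl)-2,3-dimethylbutane-1,4-diol (C4 epimer mixture)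
Product: 25 tert-butyl{4-[(2R,3R,4S,5S)-5-(3,4-dimethoxyphenyl)-3,4-dimethyloxolan-2-yl]-2,6-dimethoxyphenoxy}dimethylsilane
Conditions: BF3·OEt2 (1 equiv), CH2Cl2, −78 → −20 °C until the isomer ratio is constant; Et3N then aq NaHCO3
Reagents that add atoms: none
Why: Lewis-acid SN1 cycloetherification: a p-oxybenzylic cation is trapped by the remote hydroxyl (5-exo), and because opening and closure are reversible under BF3 both C4 epimers should converge on the thermodynamic isomer with each aryl trans to its neighbouring methyl, fixing C2 (R) beside the unchanged C3 (R), C4 (S) and C5 (S).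

Step 11
Reactants: 25 tert-butyl{4-[(2R,3R,4S,5S)-5-(3,4-dimethoxyphenyl)-3,4-dimethyloxolan-2-yl]-2,6-dimethoxyphenoxy}dimethylsilane
Product: 26 4-[(2R,3R,4S,5S)-5-(3,4-dimethoxyphenyl)-3,4-dimethyloxolan-2-yl]-2,6-dimethoxyphenol
Conditions: TBAF/AcOH (1:1), THF, 0 °C → rt
Reagents that add atoms: none
Why: Fluoride desilylation buffered with acetic acid frees the phenol without building up a phenoxide that could open the benzylic ether through a quinone methide.

**Compound list**

1 | (3E)-pent-3-en-2-one | C/C=C/C(C)=O | starting material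
2 | (2R,3E)-pent-3-en-2-ol | C[C@@H](O)/C=C/C | intermediate
3 | propanoyl chloride | CCC(=O)Cl | starting material
4 | (2R,3E)-pent-3-en-2-yl propanoate | CCC(=O)O[C@H](C)/C=C/C | intermediate
5 | lithium (1Z)-1-{[(2R,3E)-pent-3-en-2-yl]oxy}prop-1-en-1-olate (methyl cis to the allyloxy oxygen) | C/C=C(/[O-])O[C@H](C)/C=C/C.[Li+] | intermediate
6 | trimethyl{[(1E)-1-{[(2R,3E)-pent-3-en-2-yl]oxy}prop-1-en-1-yl]oxy}silane | C/C=C(/O[Si](C)(C)C)O[C@H](C)/C=C/C | intermediate
7 | trimethylsilyl (2S,3S,4E)-2,3-dimethylhex-4-enoate | C/C=C/[C@H](C)[C@H](C)C(=O)O[Si](C)(C)C | intermediate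
8 | (2S,3S,4E)-2,3-dimethylhex-4-enoic acid | C/C=C/[C@H](C)[C@H](C)C(=O)O | intermediate
9 | N,O-dimethylhydroxylamine hydrochloride | CNOC.Cl | starting material
10 | (2S,3S,4E)-1-(1H-imidazol-1-yl)-2,3-dimethylhex-4-en-1-one | C/C=C/[C@H](C)[C@H](C)C(=O)n1ccnc1 | intermediate
11 | (2S,3S,4E)-N-methoxy-N,2,3-trimethylhex-4-enamide | C/C=C/[C@H](C)[C@H](C)C(=O)N(C)OC | intermediate
12 | 4-bromo-1,2-dimethoxybenzene | COc1ccc(Br)cc1OC | starting material
13 | (3,4-dimethoxyphenyl)lithium | [Li]c1ccc(OC)c(OC)c1 | intermediate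
14 | lithium (2S,3S,4E)-1-(3,4-dimethoxyphenyl)-1-[methoxy(methyl)amino]-2,3-dimethylhex-4-en-1-olate | C/C=C/[C@H](C)[C@H](C)C([O-])(N(C)OC)c1ccc(OC)c(OC)c1.[Li+] | intermediate
15 | (2S,3S,4E)-1-(3,4-dimethoxyphenyl)-2,3-dimethylhex-4-en-1-one | C/C=C/[C@H](C)[C@H](C)C(=O)c1ccc(OC)c(OC)c1 | intermediate
16 | (1S,2S,3S,4E)-1-(3,4-dimethoxyphenyl)-2,3-dimethylhex-4-en-1-ol | C/C=C/[C@H](C)[C@H](C)[C@H](O)c1ccc(OC)c(OC)c1 | intermediate
17 | (1S,2S,3R)-1-(3,4-dimethoxyphenyl)-2,3-dimethylhexane-1,4,5-triol (4,5-diol diastereomer mixture) | CC(O)C(O)[C@H](C)[C@H](C)[C@H](O)c1ccc(OC)c(OC)c1 | intermediate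
18 | (2R,3S,4S)-4-(3,4-dimethoxyphenyl)-4-hydroxy-2,3-dimethylbutanal | O=C[C@H](C)[C@H](C)[C@H](O)c1ccc(OC)c(OC)c1 | intermediate
19 | (3R,4S,5S)-5-(3,4-dimethoxyphenyl)-3,4-dimethyloxolan-2-ol (anomer mixture) | OC1[C@H](C)[C@H](C)[C@H](O1)c2ccc(OC)c(OC)c2 | intermediate
20 | 4-bromo-2,6-dimethoxyphenol | COc1cc(Br)cc(OC)c1O | starting material
21 | (4-bromo-2,6-dimethoxyphenoxy)(tert-butyl)dimethylsilane | COc1cc(Br)cc(OC)c1O[Si](C)(C)C(C)(C)C | intermediate
22 | {4-[tert-butyl(dimethyl)silyl]oxy-3,5-dimethoxyphenyl}lithium | [Li]c1cc(OC)c(O[Si](C)(C)C(C)(C)C)c(OC)c1 | intermediate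
23 | lithium (1S,2S,3R)-1-(3,4-dimethoxyphenyl)-2,3-dimethyl-4-oxobutan-1-olate | O=C[C@H](C)[C@H](C)[C@H]([O-])c1ccc(OC)c(OC)c1.[Li+] | intermediate
24 | (1S,2S,3R)-4-{4-[tert-butyl(dimethyl)silyl]oxy-3,5-dimethoxyphenyl}-1-(3,4-dimethoxyphenyl)-2,3-dimethylbutane-1,4-diol (C4 epimer mixture) | COc1cc(cc(OC)c1O[Si](C)(C)C(C)(C)C)C(O)[C@H](C)[C@H](C)[C@H](O)c2ccc(OC)c(OC)c2 | intermediate
25 | tert-butyl{4-[(2R,3R,4S,5S)-5-(3,4-dimethoxyphenyl)-3,4-dimethyloxolan-2-yl]-2,6-dimethoxyphenoxy}dimethylsilane | COc1cc(cc(OC)c1O[Si](C)(C)C(C)(C)C)[C@H]3[C@H](C)[C@H](C)[C@H](O3)c2ccc(OC)c(OC)c2 | intermediate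
26 | 4-[(2R,3R,4S,5S)-5-(3,4-dimethoxyphenyl)-3,4-dimethyloxolan-2-yl]-2,6-dimethoxyphenol | COc1cc(cc(OC)c1O)[C@H]2[C@H](C)[C@H](C)[C@H](O2)c3ccc(OC)c(OC)c3 | target

**Totals and risks**

Total step count: 11. Longest linear sequence: 10 (steps 1–7 and 9–11, from 1); step 8 is a one-step side branch.

Most likely to fail, 1 — step 3. The erythro/threo ratio depends on the enolate geometry (about 9:1 at best), and the threo acid would carry through to the 3,4-trans-dimethyl series. Fallback, setting out from 2 and coming back at 15: alcohol 2 is heated with N,N-dimethylpropanamide dimethyl acetal (xylene, 140 °C, methanol distilled off; Eschenmoser–Claisen). This forms the ketene N,O-acetal F1, whose methyl is held cis to the allyloxy oxygen by allylic strain against NMe2 rather than by kinetic deprotonation. It rearranges through the same chair to the amide (2S,3S,4E)-N,N,2,3-tetramethylhex-4-enamide F2. Aryllithium 13 (from 12) then adds to F2 (THF, −78 → 0 °C) and gives ketone 15 directly, replacing steps 2–5.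

Most likely to fail, 2 — step 9. Ring opening of the lithium lactolate is slow, excess aryllithium is consumed, and the transient α-methyl aldehyde can enolise and lose the cis-dimethyl relationship. Fallback, setting out from 19 and coming back at 24: lactol 19 is oxidised (TEMPO cat., PhI(OAc)2, CH2Cl2) to the lactone (3R,4S,5S)-5-(3,4-dimethoxyphenyl)-3,4-dimethyloxolan-2-one F3. One equivalent of aryllithium 22 at −78 °C acylates cleanly to the cyclic hemiketal F4. NaBH4 (MeOH, 0 °C) reduces F4 through its open hydroxy-ketone form to diol 24.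

Most likely to fail, 3 — step 10. Kinetic closure can leave an aryl cis to its neighbouring methyl, and over-exposure to acid can give styrene or aryltetralin (Friedel–Crafts) by-products from the benzylic cation. Fallback, setting out from 19 and coming back at 25: lactol 19 is treated with benzenesulfinic acid and CaCl2 (CH2Cl2) to give the anomeric sulfone F5. The arylzinc bromide F6, made from aryllithium 22 and ZnBr2, displaces sulfinate through the cyclic oxocarbenium ion (THF, rt). It enters anti to the two cis methyls, so 25 is formed by C–C instead of C–O bond formation and steps 9–10 are bypassed.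

**Further compounds**

F1 | step 3 | (1Z)-N,N-dimethyl-1-{[(2R,3E)-pent-3-en-2-yl]oxy}prop-1-en-1-amine | C/C=C(/N(C)C)O[C@H](C)/C=C/C
F2 | step 3 | (2S,3S,4E)-N,N,2,3-tetramethylhex-4-enamide | C/C=C/[C@H](C)[C@H](C)C(=O)N(C)C
F3 | step 9 | (3R,4S,5S)-5-(3,4-dimethoxyphenyl)-3,4-dimethyloxolan-2-one | O=C1[C@H](C)[C@H](C)[C@H](O1)c2ccc(OC)c(OC)c2
F4 | step 9 | (3R,4S,5S)-2-{4-[tert-butyl(dimethyl)silyl]oxy-3,5-dimethoxyphenyl}-5-(3,4-dimethoxyphenyl)-3,4-dimethyloxolan-2-ol (anomer mixture) | OC1(c2cc(OC)c(O[Si](C)(C)C(C)(C)C)c(OC)c2)[C@H](C)[C@H](C)[C@H](O1)c3ccc(OC)c(OC)c3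
F5 | step 10 | (3R,4S,5S)-2-(benzenesulfonyl)-5-(3,4-dimethoxyphenyl)-3,4-dimethyloxolane (anomer mixture) | O=S(=O)(c1ccccc1)C1[C@H](C)[C@H](C)[C@H](O1)c2ccc(OC)c(OC)c2
F6 | step 10 | {4-[tert-butyl(dimethyl)silyl]oxy-3,5-dimethoxyphenyl}zinc bromide | COc1cc([Zn]Br)cc(OC)c1O[Si](C)(C)C(C)(C)C
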